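Which flask, north-west or east, ends with the larger lead of right-handed substrate, and how large is that lead?

| flask | left-handed substrate | right-handed substrate | partner | free catalyst | impurity | remark | time |
|---|---|---|---|---|---|---|---|
| delta | 20 mM | 20 mM | 25 mM | 1 mM | 1.2 mM | run made earlier |  |
| alpha | 20 mM | 20 mM | 91 mM | 1 mM | 1.2 mM | run made earlier |  |
| north-west | 20 mM | 20 mM | 20.0 mM | 1.0 mM | 1.2 mM |  | 2.0 h |
| east | 20 mM | 20 mM | 60.0 mM | 1.0 mM | 1.2 mM |  | 2.0 h |

- delta (time / min: right-handed substrate / %, left-handed substrate / %): 10.0: 44, 38; 20.0: 43, 40; 30.0: 42, 39; 60.0: 41, 35; 120: 43, 36
- alpha (time / min: right-handed substrate / %, left-handed substrate / %): 25.0: 25, 16; 50.0: 26, 11; 80.0: 30, 14; 90.0: 27, 16; 120: 25, 14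

(each reading ± 2 percentage points)

- free catalyst is single-handed; left-handed substrate and right-handed substrate are mirror images of each other, charged as a racemate, each of them at the stated concentration
- an excess is below zero if the other one leads

- the flask that ends with the higher excess of right-handed substrate over left-handed substrate among what is left of the two, or "neither" when 2 percentage points or less lies between them (north-west / east / neither)
- excess of right-handed substrate over left-handed substrate among what is left of the two at the end, north-west
- excess of right-handed substrate over left-handed substrate among what is left of the two at the end, east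

Both runs look flat: delta from 10.0 min to 120 min, alpha from 25.0 min to 120 min. Is this equilibrium? No: mirror images would stand level there, and right-handed substrate leads, so this is kinetic control, stopped early. Did partner stop it? Delta averages 42.6 % right-handed and 37.6 % left-handed. At one partner per substrate, the substrate lost in delta stands for 7.92 mM of partner, less than the 25 mM charged. I suspect the catalyst, as impurity is more than catalyst.

I take each substrate to fall in proportion to itself, [partner] and [free catalyst]. Delta, alpha, north-west and east differ in the partner charged, not in catalyst or impurity. If the catalyst lasts equally long in each, the final log ratio grows in step with partner. Delta gives 0.125. Alpha, with 26.6 % and 14.2 %, gives 0.628. Pooled, that is 0.00649 mM⁻¹, my split per mM: the plateau's ln([right-handed substrate]/[left-handed substrate]) over the partner charged.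

But [partner] falls during a run. By the same count, delta uses 31.7 % of its charge and alpha 26.0 %, and the pooled figure carries that correction with it. Worse, the runs separately give 0.00499 mM⁻¹ and 0.00690 mM⁻¹. Scatter carries to 0.00149 mM⁻¹ on that gap, and the gap is less than two such scatters. I keep one value.

The excess is (ratio minus one)/(ratio plus one). So I reckon 6.48 % for north-west and 19.2 % for east.

The forecast says east, with 5.6 % (4.3 % to 7 %) and 19 % (16 % to 22 %), on the ground that “the catalyst's lifetime is roughly fixed”. It stands below me on north-west and level with me on east.

The flasks give east: 6.11 % for north-west and 18.8 % for east, both inside the forecast's ranges.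

    partner + free catalyst + left-handed substrate → free catalyst + left-handed product (k = 290 M⁻² s⁻¹)
    partner + free catalyst + right-handed substrate → free catalyst + right-handed product (k = 150 M⁻² s⁻¹)
    partner ⇌ dormant form (K = 1.10, k = 0.00200 s⁻¹)
    free catalyst + impurity → spent catalyst (k = 22.0 M⁻¹ s⁻¹)
    2 free catalyst ⇌ resting dimer, settled at all times (K = 9000 M⁻¹)

Read back, the split per mM is 0.00612 mM⁻¹ in north-west and 0.00633 mM⁻¹ in east. The neighbour is north-west with 34 mM of partner. Partner ends at 31 % of charge in north-west, 32 % in the neighbour and 34 % in east, while dormant form holds 6.84 mM, 12.0 mM and 22.2 mM. My split gives it a ratio of 1.25 and an excess of 11.0 %. The neighbour ends at 10.5 %.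

The runs were computed with made-up constants, noise included.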